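**Plan**

- The handle is C3 of ring B (the pyranone): a bare CH between C2, which carries O1 and the benzyl group, and the C4 carbonyl carbon. Ring B is therefore the furan ring of a 2-benzylbenzofuran-3-ol plus one carbon.
- Retrosynthesis first removes the methyl groups and places Cl on C3, then cuts C2–C3 and C3–C4 to excise C3, which leaves a 2-benzyl-3-silyloxybenzofuran.
- The C2–CH2 bond is cut next as the C=C bond of an aurone (aldol). The furanone is cut at O1–C2 and aryl–C(=O) (Williamson, Friedel–Crafts), the heptyl chain at its benzylic C=C (Wittig), and the carboxyl group at aryl–CO2H (aryllithium plus CO2).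
- Forward: ring A receives its chain, the five-membered ring is closed on it, the ring C aldehyde acid is joined by aldol condensation, and ring B arises last by one-carbon expansion of the furan ring, followed by dechlorination and demethylation.
- Stereochemistry: the target has no stereocentre; the alkene geometries, the C2 centre of the dihydroaurone and the cyclopropane centres are all erased on the way.

Key step: step 11

Remark: Friedel–Crafts acylation of 5 is assumed to enter between the heptyl chain and a methoxy group (para to the second methoxy group), as it does for orcinol dimethyl ether.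

**Route**

Step 1
Reactants: 1 3,5-dimethoxybenzaldehyde; 2 hexyltriphenylphosphonium bromide
Product: 4 1-(hept-1-en-1-yl)-3,5-dimethoxybenzene (E/Z mixture), via hexylidenetriphenylphosphorane 3 (not isolated)
Conditions: 2, KOt-Bu, THF, 0 °C; then 1, 0 °C to rt
Reagents that add atoms: none
Why: Wittig olefination of an aromatic aldehyde by a non-stabilised ylide is dependable, and the E/Z ratio is of no consequence because the alkene is saturated in step 2.

Step 2
Reactants: 4 1-(hept-1-en-1-yl)-3,5-dimethoxybenzene
Product: 5 1-heptyl-3,5-dimethoxybenzene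
Conditions: H2 (1 atm), 10% Pd/C, EtOAc, rt
Reagents that add atoms: none
Why: Heterogeneous catalytic hydrogenation saturates the styrene-type double bond under conditions that leave aryl methyl ethers untouched.

Step 3
Reactants: 5 1-heptyl-3,5-dimethoxybenzene; 6 chloroacetyl chloride
Product: 8 2-chloro-1-(2-heptyl-6-hydroxy-4-methoxyphenyl)ethanone, via dimethoxy chloroketone 7 (not isolated)
Conditions: AlCl3 (2.5 equiv), CH2Cl2, 0 °C to reflux; ice/aq. HCl
Reagents that add atoms: none
Why: Friedel–Crafts acylation should enter the ring position para to one methoxy group and flanked by the chain and the other methoxy group, the site preferred by 5-alkylresorcinol dimethyl ethers, and the excess AlCl3 then cleaves only the methyl ether ortho to the new ketone by chelation-assisted demethylation.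

Step 4
Reactants: 8 2-chloro-1-(2-heptyl-6-hydroxy-4-methoxyphenyl)ethanone
Product: 9 4-heptyl-6-methoxy-1-benzofuran-3(2H)-one
Conditions: NaOAc, MeOH, reflux
Reagents that add atoms: none
Why: Intramolecular Williamson etherification (5-exo-tet attack of the phenoxide on the alpha-chloroketone) is the standard closure of benzofuran-3(2H)-ones.

Step 5
Reactants: 1 3,5-dimethoxybenzaldehyde
Product: 10 2-bromo-3,5-dimethoxybenzaldehyde
Conditions: Br2, AcOH, rt
Reagents that add atoms: bromine, BrBr
Why: Electrophilic aromatic bromination goes to C2, which is para to one methoxy group and ortho to the other, the well-established site for this aldehyde.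

Step 6
Reactants: 10 2-bromo-3,5-dimethoxybenzaldehyde
Product: 11 2-bromo-1-(dimethoxymethyl)-3,5-dimethoxybenzene
Conditions: HC(OMe)3, p-TsOH (cat.), MeOH, 60 °C
Reagents that add atoms: trimethyl orthoformate, COC(OC)OC; methanol, CO
Why: Acid-catalysed acetalisation with the orthoformate as water scavenger masks the aldehyde against n-BuLi.

Step 7
Reactants: 11 2-bromo-1-(dimethoxymethyl)-3,5-dimethoxybenzene
Product: 14 3-hydroxy-5,7-dimethoxy-2-benzofuran-1(3H)-one, via aryllithium 12 (not isolated), via lithium carboxylate 13 (not isolated)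
Conditions: n-BuLi, THF, −78 °C; CO2 (g); then 2 M HCl, THF, rt
Reagents that add atoms: carbon dioxide, O=C=O; water, O
Why: Bromine–lithium exchange outruns any attack on the acetal, carboxylation of the aryllithium with CO2 installs the carboxyl group, and aqueous acid hydrolyses the acetal to the 2-formylbenzoic acid, which rests as its lactol (3-hydroxyphthalide) tautomer.

Step 8
Reactants: 9 4-heptyl-6-methoxy-1-benzofuran-3(2H)-one; 14 3-hydroxy-5,7-dimethoxy-2-benzofuran-1(3H)-one
Product: 16 methyl 2-[(Z)-(4-heptyl-6-methoxy-3-oxo-1-benzofuran-2(3H)-ylidene)methyl]-4,6-dimethoxybenzoate, via potassium aurone carboxylate 15 (not isolated)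
Conditions: KOH (2.5 equiv), MeOH, 50 °C; evaporate; then MeI, DMF, rt
Reagents that add atoms: iodomethane, CI
Why: In this aldol condensation (aurone synthesis) the lactol opens in KOH to the formyl carboxylate, whose carboxylate cannot trap the aldolate as a phthalide, so E1cB dehydration should give the thermodynamically favoured Z-aurone, and the potassium carboxylate is then esterified by SN2 alkylation with MeI.

Step 9
Reactants: 16 methyl 2-[(Z)-(4-heptyl-6-methoxy-3-oxo-1-benzofuran-2(3H)-ylidene)methyl]-4,6-dimethoxybenzoate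
Product: 17 methyl 2-[(4-heptyl-6-methoxy-3-oxo-2,3-dihydro-1-benzofuran-2-yl)methyl]-4,6-dimethoxybenzoate (racemic)
Conditions: H2 (1 atm), 10% Pd/C, EtOAc, rt, stopped after 1 equiv H2
Reagents that add atoms: none
Why: Catalytic hydrogenation of the exocyclic enone double bond of aurones to 2-benzylbenzofuran-3(2H)-ones is routine, and the new C2 centre is racemic and erased in step 10.

Step 10
Reactants: 17 methyl 2-[(4-heptyl-6-methoxy-3-oxo-2,3-dihydro-1-benzofuran-2-yl)methyl]-4,6-dimethoxybenzoate
Product: 18 methyl 2-{[3-(tert-butyldimethylsilyloxy)-4-heptyl-6-methoxy-1-benzofuran-2-yl]methyl}-4,6-dimethoxybenzoate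
Conditions: TBSOTf, Et3N, CH2Cl2, 0 °C, argon; used without storage
Reagents that add atoms: tert-butyldimethylsilyl trifluoromethanesulfonate, CC(C)(C)[Si](C)(C)OS(=O)(=O)C(F)(F)F
Why: Soft enolisation and O-silylation of a ketone with a silyl triflate and Et3N is standard, here helped by the gain of furan aromaticity, and the ester has no alpha-hydrogen to interfere.

Step 11
Reactants: 18 methyl 2-{[3-(tert-butyldimethylsilyloxy)-4-heptyl-6-methoxy-1-benzofuran-2-yl]methyl}-4,6-dimethoxybenzoate; 19 sodium trichloroacetate
Product: 22 methyl 2-[(3-chloro-5-heptyl-7-methoxy-4-oxo-4H-chromen-2-yl)methyl]-4,6-dimethoxybenzoate, via dichlorocyclopropane 20 (not isolated), via silyloxybenzopyrylium chloride 21 (not isolated)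
Conditions: 19 (4 equiv), DME, reflux (85 °C), argon
Reagents that add atoms: none
Why: Proposed new method: thermal decarboxylation of 19 releases the trichloromethyl anion, which loses chloride to give dichlorocarbene without base or protic nucleophile, and this electrophilic carbene should add in a [2+1] fashion to the C2=C3 bond of 18, the only alkene present and one that carries two oxygen donors. The 1,1-dichlorocyclopropane 20 is then set up for the cyclopropyl-to-allyl cation electrocyclic opening: disrotatory cleavage of the former C2–C3 bond with departure of the endo chloride gives the 3-chloro-4-silyloxybenzopyrylium ion 21, stabilised by O1 and the silyloxy group, and chloride takes the silyl group from oxygen to unveil the C4 carbonyl of an aromatic pyranone. The closest known reactions are the dihalocarbene ring expansion of cyclic silyl enol ethers to 2-halo-2-enones, the expansion of indenes and benzofurans to 2-halonaphthalenes and 3-halochromenes, and the Ciamician–Dennstedt rearrangement. Ring B is closed not by a cyclisation but by insertion of one carbon into the furan ring: a three-membered ring is formed by cheletropic addition and opened with enlargement to the six-membered ring, which creates the C2–C3 and C3–C4 bonds. No stereocentre remains, since the two of 20 are lost on opening. The selectivity needed is that of the carbene for the silyl enol ether over the methoxyarene rings, the ester and the benzylic C–H bonds, which the far higher nucleophilicity of the doubly oxygenated enol ether bond should secure, while base-free generation keeps the silyl ether and the ester intact until the cation has formed.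

Step 12
Reactants: 22 methyl 2-[(3-chloro-5-heptyl-7-methoxy-4-oxo-4H-chromen-2-yl)methyl]-4,6-dimethoxybenzoate
Product: 23 methyl 2-[(5-heptyl-7-methoxy-4-oxo-4H-chromen-2-yl)methyl]-4,6-dimethoxybenzoate
Conditions: H2 (1 atm), 10% Pd/C, Et3N, EtOAc, rt, stopped after 1 equiv H2
Reagents that add atoms: none
Why: Catalytic hydrodechlorination of a vinylic chloride alpha to a carbonyl is fast when Et3N traps the HCl, whereas the C2=C3 bond of a 2-substituted chromone is reduced only slowly at 1 atm.

Step 13
Reactants: 23 methyl 2-[(5-heptyl-7-methoxy-4-oxo-4H-chromen-2-yl)methyl]-4,6-dimethoxybenzoate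
Product: 24 siphulin, 2-[(5-heptyl-7-hydroxy-4-oxo-4H-chromen-2-yl)methyl]-4,6-dihydroxybenzoic acid
Conditions: BBr3 (10 equiv), CH2Cl2, −78 °C to rt; ice-water work-up
Reagents that add atoms: none
Why: BBr3 dealkylation (Lewis acid activation, then SN2 attack of bromide on the methyl group) should cleave the three aryl methyl ethers and, by the same O–alkyl cleavage, the hindered methyl ester, and a cold work-up hydrolyses the borates without decarboxylating the product.

**Compound list**

1 | 3,5-dimethoxybenzaldehyde | COc1cc(C=O)cc(OC)c1 | starting material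
2 | hexyltriphenylphosphonium bromide | CCCCCC[P+](c1ccccc1)(c1ccccc1)c1ccccc1.[Br-] | starting material
3 | hexylidenetriphenylphosphorane (not isolated) | CCCCCC=P(c1ccccc1)(c1ccccc1)c1ccccc1 | intermediate
4 | 1-(hept-1-en-1-yl)-3,5-dimethoxybenzene (E/Z mixture, Z isomer drawn) | CCCCC/C=C\c1cc(OC)cc(OC)c1 | intermediate
5 | 1-heptyl-3,5-dimethoxybenzene | CCCCCCCc1cc(OC)cc(OC)c1 | intermediate
6 | chloroacetyl chloride | ClCC(=O)Cl | starting material
7 | 2-chloro-1-(2-heptyl-4,6-dimethoxyphenyl)ethanone (not isolated) | CCCCCCCc1cc(OC)cc(OC)c1C(=O)CCl | intermediate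
8 | 2-chloro-1-(2-heptyl-6-hydroxy-4-methoxyphenyl)ethanone | CCCCCCCc1cc(OC)cc(O)c1C(=O)CCl | intermediate
9 | 4-heptyl-6-methoxy-1-benzofuran-3(2H)-one | CCCCCCCc1cc(OC)cc2OCC(=O)c12 | intermediate
10 | 2-bromo-3,5-dimethoxybenzaldehyde | COc1cc(C=O)c(Br)c(OC)c1 | intermediate
11 | 2-bromo-1-(dimethoxymethyl)-3,5-dimethoxybenzene | COc1cc(C(OC)OC)c(Br)c(OC)c1 | intermediate
12 | [2-(dimethoxymethyl)-4,6-dimethoxyphenyl]lithium (not isolated) | COc1cc(C(OC)OC)c([Li])c(OC)c1 | intermediate
13 | lithium 2-(dimethoxymethyl)-4,6-dimethoxybenzoate (not isolated) | [Li+].COc1cc(C(OC)OC)c(C(=O)[O-])c(OC)c1 | intermediate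
14 | 3-hydroxy-5,7-dimethoxy-2-benzofuran-1(3H)-one (racemic lactol of 2-formyl-4,6-dimethoxybenzoic acid) | COc1cc(OC)c2C(=O)OC(O)c2c1 | intermediate
15 | potassium 2-[(Z)-(4-heptyl-6-methoxy-3-oxo-1-benzofuran-2(3H)-ylidene)methyl]-4,6-dimethoxybenzoate (not isolated) | [K+].CCCCCCCc1cc(OC)cc2c1C(=O)/C(=C/c1cc(OC)cc(OC)c1C(=O)[O-])O2 | intermediate
16 | methyl 2-[(Z)-(4-heptyl-6-methoxy-3-oxo-1-benzofuran-2(3H)-ylidene)methyl]-4,6-dimethoxybenzoate | CCCCCCCc1cc(OC)cc2c1C(=O)/C(=C/c1cc(OC)cc(OC)c1C(=O)OC)O2 | intermediate
17 | methyl 2-[(4-heptyl-6-methoxy-3-oxo-2,3-dihydro-1-benzofuran-2-yl)methyl]-4,6-dimethoxybenzoate (racemic) | CCCCCCCc1cc(OC)cc2OC(Cc3cc(OC)cc(OC)c3C(=O)OC)C(=O)c12 | intermediate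
18 | methyl 2-{[3-(tert-butyldimethylsilyloxy)-4-heptyl-6-methoxy-1-benzofuran-2-yl]methyl}-4,6-dimethoxybenzoate | CCCCCCCc1cc(OC)cc2oc(Cc3cc(OC)cc(OC)c3C(=O)OC)c(O[Si](C)(C)C(C)(C)C)c12 | intermediate
19 | sodium trichloroacetate | [Na+].[O-]C(=O)C(Cl)(Cl)Cl | starting material
20 | 1,1-dichlorocyclopropane adduct across C2–C3 of 18 (racemic, cis-fused, not isolated) | CCCCCCCc1cc(OC)cc2OC3(Cc4cc(OC)cc(OC)c4C(=O)OC)C(Cl)(Cl)C3(O[Si](C)(C)C(C)(C)C)c12 | intermediate
21 | 4-(tert-butyldimethylsilyloxy)-3-chloro-2-[3,5-dimethoxy-2-(methoxycarbonyl)benzyl]-5-heptyl-7-methoxychromenylium chloride (not isolated) | CCCCCCCc1cc(OC)cc2[o+]c(Cc3cc(OC)cc(OC)c3C(=O)OC)c(Cl)c(O[Si](C)(C)C(C)(C)C)c12.[Cl-] | intermediate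
22 | methyl 2-[(3-chloro-5-heptyl-7-methoxy-4-oxo-4H-chromen-2-yl)methyl]-4,6-dimethoxybenzoate | CCCCCCCc1cc(OC)cc2oc(Cc3cc(OC)cc(OC)c3C(=O)OC)c(Cl)c(=O)c12 | intermediate
23 | methyl 2-[(5-heptyl-7-methoxy-4-oxo-4H-chromen-2-yl)methyl]-4,6-dimethoxybenzoate | CCCCCCCc1cc(OC)cc2oc(Cc3cc(OC)cc(OC)c3C(=O)OC)cc(=O)c12 | intermediate
24 | siphulin, 2-[(5-heptyl-7-hydroxy-4-oxo-4H-chromen-2-yl)methyl]-4,6-dihydroxybenzoic acid | CCCCCCCc1cc(O)cc2oc(Cc3cc(O)cc(O)c3C(=O)O)cc(=O)c12 | target

**Step count and risks**

Total step count: 13. Longest linear sequence: 10 steps (steps 1, 2, 3, 4, 8, 9, 10, 11, 12, 13).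

Step 11 (new method). Cyclopropanation may be too slow, because the C2=C3 bond is tetrasubstituted, flanked by the heptyl and benzyl groups and part of an aromatic furan, so the carbene could be consumed elsewhere. Premature loss of the silyl group at 85 °C would also return the ketone. The fallback uses the known intramolecular ester Wittig synthesis of chromones; it leaves the route at 8 and rejoins it at 23, so step 12 is no longer needed.
- PPh3 in MeCN at reflux should convert 8 into [2-(2-heptyl-6-hydroxy-4-methoxyphenyl)-2-oxoethyl]triphenylphosphonium chloride F1, which aqueous Na2CO3 deprotonates to the stabilised ylide 1-(2-heptyl-6-hydroxy-4-methoxyphenyl)-2-(triphenylphosphoranylidene)ethanone F2.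
- Separately, commercial methyl 2,4-dimethoxy-6-methylbenzoate (COC(=O)c1c(C)cc(OC)cc1OC) is deprotonated at its benzylic methyl group with LiN(i-Pr)2 (THF, −78 °C) to methyl 2-(lithiomethyl)-4,6-dimethoxybenzoate F3. CO2 and acidic work-up turn this into [3,5-dimethoxy-2-(methoxycarbonyl)phenyl]acetic acid F4, and (COCl)2 with catalytic DMF gives methyl 2-(2-chloro-2-oxoethyl)-4,6-dimethoxybenzoate F5.
- Acylation of the phenol of F2 with F5 (pyridine, toluene, rt) gives the aryl ester 3-heptyl-5-methoxy-2-[(triphenylphosphoranylidene)acetyl]phenyl [3,5-dimethoxy-2-(methoxycarbonyl)phenyl]acetate F6. Heating in toluene then closes ring B by Wittig reaction of the ylide with the ester carbonyl, giving 23 and Ph3PO.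

Step 12. Saturation of the C2=C3 bond of ring B may compete with hydrogenolysis of the C–Cl bond, so that chromone and chromanone form together. The fallback accepts the over-reduction. Starting from 22, prolonged hydrogenation (H2, 10% Pd/C, Et3N, EtOAc/MeOH) is driven to methyl 2-[(5-heptyl-7-methoxy-4-oxochroman-2-yl)methyl]-4,6-dimethoxybenzoate F7 (racemic). The enone is then restored by aerobic dehydrogenation (Pd(OCOCF3)2, DMSO, O2, AcOH, 80 °C), which returns to the route at 23.

Step 13. O–alkyl cleavage of the hindered methyl ester may lag behind ether cleavage, and the long exposure then needed invites loss of CO2 from the electron-rich 2,4-dihydroxybenzoic acid during acidic work-up. The fallback separates the two tasks. Starting from 23, SN2 demethylation of the ester with LiI in pyridine at reflux, followed by acidification, should give 2-[(5-heptyl-7-methoxy-4-oxo-4H-chromen-2-yl)methyl]-4,6-dimethoxybenzoic acid F8. A shorter, colder BBr3 treatment (CH2Cl2, −78 to 0 °C), which now has only aryl ethers to cleave, then gives 24.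

**Further compounds**

F1 | step 11 | [2-(2-heptyl-6-hydroxy-4-methoxyphenyl)-2-oxoethyl]triphenylphosphonium chloride | CCCCCCCc1cc(OC)cc(O)c1C(=O)C[P+](c1ccccc1)(c1ccccc1)c1ccccc1.[Cl-]
F2 | step 11 | 1-(2-heptyl-6-hydroxy-4-methoxyphenyl)-2-(triphenylphosphoranylidene)ethanone | CCCCCCCc1cc(OC)cc(O)c1C(=O)C=P(c1ccccc1)(c1ccccc1)c1ccccc1
F3 | step 11 | methyl 2-(lithiomethyl)-4,6-dimethoxybenzoate | COC(=O)c1c(C[Li])cc(OC)cc1OC
F4 | step 11 | [3,5-dimethoxy-2-(methoxycarbonyl)phenyl]acetic acid | COC(=O)c1c(CC(=O)O)cc(OC)cc1OC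
F5 | step 11 | methyl 2-(2-chloro-2-oxoethyl)-4,6-dimethoxybenzoate | COC(=O)c1c(CC(=O)Cl)cc(OC)cc1OC
F6 | step 11 | 3-heptyl-5-methoxy-2-[(triphenylphosphoranylidene)acetyl]phenyl [3,5-dimethoxy-2-(methoxycarbonyl)phenyl]acetate | CCCCCCCc1cc(OC)cc(OC(=O)Cc2cc(OC)cc(OC)c2C(=O)OC)c1C(=O)C=P(c1ccccc1)(c1ccccc1)c1ccccc1
F7 | step 12 | methyl 2-[(5-heptyl-7-methoxy-4-oxochroman-2-yl)methyl]-4,6-dimethoxybenzoate (racemic) | CCCCCCCc1cc(OC)cc2OC(Cc3cc(OC)cc(OC)c3C(=O)OC)CC(=O)c12
F8 | step 13 | 2-[(5-heptyl-7-methoxy-4-oxo-4H-chromen-2-yl)methyl]-4,6-dimethoxybenzoic acid | CCCCCCCc1cc(OC)cc2oc(Cc3cc(OC)cc(OC)c3C(=O)O)cc(=O)c12
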